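The labels are: C1 prenyl bridgehead, C2–C4 dicarbonyl bridge, C5 methyl bridgehead, C6–C7–C8 carbon bridge (C8 = CMe2), C9 bridging ketone. The trione ring C1–C2–C3–C4–C5–C9 is cut at C1–C9 and C4–C5: a formal [4+2] of a ketene (C9=C5) with a 1,3-dioxygenated C1–C4 dienolate, both already linked by C6–C7–C8. The precursor is open-chain: a γ-lactone (C9 acyl donor, ring oxygen on C7) joined through C8 to a β-methoxy enoate. One anionic cascade closes both rings and sets both quaternary bridgeheads from the C7 carbinol centre, set by catalytic reduction. C7 is then erased and rebuilt: exo-face hydroboration of a C7 methylene and Suzuki coupling place the prenyl group endo.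

Key step: step 5

Remark: the enolized β-triketone of the target is drawn as the C4-enol/C2-keto tautomer; the tautomers interconvert, so the route aims at the compound whichever tautomer is drawn.
Remark: bicyclic names use the atom labels above as locants; exo means away from the C2–C4 bridge, endo toward it.
Remark: compounds 5 and 9–13 are carried as mixtures at C1 and/or C5, because both centres become planar in step 5.

Step 1
Reactants: 1 isobutyric acid; 2 methyl (E)-4-bromo-3-methoxybut-2-enoate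
Product: 3 (E)-4,6-dimethoxy-2,2-dimethyl-6-oxohex-4-enoic acid
Conditions: LiN(i-Pr)2 (LDA, 2.1 equiv), THF, 0 °C → 40 °C; then 2, −78 °C → 0 °C; 1 M HCl
Reagents that add atoms: methyl (E)-4-bromo-3-methoxybut-2-enoate (2), COC(=O)/C=C(\CBr)OC
Why: The α-lithiated carboxylate (carboxylic acid dianion) should displace the allylic-type bromide in an SN2 enolate alkylation, which creates the quaternary C8 and the C8–C1 bond without any stereocentre.

Step 2
Reactants: 3 (E)-4,6-dimethoxy-2,2-dimethyl-6-oxohex-4-enoic acid; 4 prenyl bromide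
Product: 5 (E)-4,6-dimethoxy-2,2-dimethyl-3-(3-methylbut-2-en-1-yl)-6-oxohex-4-enoic acid (racemic)
Conditions: LiN(i-Pr)2 (2.2 equiv), THF–DMPU, −78 °C; then 4, −78 °C → −20 °C; 1 M HCl
Reagents that add atoms: prenyl bromide (4), CC(C)=CCBr
Why: The γ-proton of the (E)-β-methoxy enoate is removed next to the spectator carboxylate and the dienolate should be alkylated at its γ-carbon C1 (vinylogous enolate alkylation, which keeps the push–pull conjugation); C1 forms as a racemate, harmless because it is planarized again in step 5.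

Step 3
Reactants: 5 (E)-4,6-dimethoxy-2,2-dimethyl-3-(3-methylbut-2-en-1-yl)-6-oxohex-4-enoic acid; 6 methyl 3-bromo-2-methylpropanoate (racemic)
Product: 9 dimethyl (E)-3-methoxy-5,5,8-trimethyl-4-(3-methylbut-2-en-1-yl)-6-oxonon-2-enedioate, via acid chloride 7 (not isolated), via alkylzinc bromide 8 (not isolated)
Conditions: 5, Ghosez's reagent (1-chloro-N,N,2-trimethylprop-1-en-1-amine), CH2Cl2, 0 °C → 23 °C; separately 6, Zn dust, LiCl, THF, 40 °C; combine, Pd(PPh3)4 (5 mol %), THF, 0 °C → 23 °C
Reagents that add atoms: methyl 3-bromo-2-methylpropanoate (6), COC(=O)C(C)CBr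
Why: Negishi acylation, in which the hindered acid chloride made under neutral conditions should couple with the ester-bearing alkylzinc bromide to give the C7 ketone while esters, enol ether and alkene stay untouched; C5 forms unselectively, harmless for the reason given in step 2.

Step 4
Reactants: 9 dimethyl (E)-3-methoxy-5,5,8-trimethyl-4-(3-methylbut-2-en-1-yl)-6-oxonon-2-enedioate
Product: 11 methyl (2E)-3-methoxy-5-methyl-5-[(2S)-4-methyl-5-oxooxolan-2-yl]-4-(3-methylbut-2-en-1-yl)hex-2-enoate, via hydroxy diester 10 (not isolated)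
Conditions: (R)-2-methyl-CBS-oxazaborolidine (10 mol %), catecholborane, toluene, −78 °C → −20 °C; MeOH; then PPTS (cat.), CH2Cl2, 23 °C
Reagents that add atoms: none
Why: Corey–Bakshi–Shibata reduction, in which the catalyst distinguishes the tert-alkyl flank (C8) from the CH2 flank (C6) of the ketone and should give the (S)-carbinol at C7, the only centre set by a chiral reagent; the γ-hydroxy ester then lactonizes with loss of methanol.

Step 5
Reactants: 11 methyl (2E)-3-methoxy-5-methyl-5-[(2S)-4-methyl-5-oxooxolan-2-yl]-4-(3-methylbut-2-en-1-yl)hex-2-enoate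
Product: 14 (1S,5R,7S)-7-hydroxy-2-methoxy-5,8,8-trimethyl-1-(3-methylbut-2-en-1-yl)bicyclo[3.3.1]non-2-ene-4,9-dione (7-exo alcohol), via hydroxy ketene 12 (not isolated), via cyclohexanone 13 (not isolated)
Conditions: LiN(i-Pr)2 (2.4 equiv), THF–DMPU, −78 °C → 0 °C; cold 1 M HCl
Reagents that add atoms: none
Why: The base removes the lactone α-proton (C5–H) and the γ-proton (C1–H) of the β-methoxy enoate; on warming, the lactone enolate should open (E1cB, C7 alkoxide as leaving group) to the C5=C9 ketene, which the tethered dienolate attacks through C1 to form C1–C9 and leave the C9/C5 enolate, and this enolate then attacks the C4 ester with loss of methoxide to form C4–C5. The closest known reaction types are the γ-acylation of β-alkoxy enoate dienolates (vinylogous Claisen) and the Dieckmann condensation, combined as in tandem Claisen–Dieckmann routes to bicyclo[3.3.1]nonane triones; overall it is a stepwise ionic [4+2] of a ketene with a 1,3-dioxygenated diene. The cyclohexanone ring (C1–C8–C7–C6–C5–C9) closes by 6-exo attack of the exocyclic dienolate carbon on the ketene carbonyl carbon, and the second ring (C1–C2–C3–C4–C5–C9) by 6-(enolendo)-exo-trig attack of C5 on the ester, which the (E)-enol ether holds cis to C1. C1 is controlled by the C7 centre: in the chair-like closure the C7–OLi group is equatorial and the flat dienolate arm on C1 should take the axial site, where it avoids allylic strain with the C8 methyl groups, so C2 ends trans to the C7 oxygen (7-exo alcohol); C5 is then dictated by C1, because the arm can reach C5 only on its own face. The step needs γ- over α-acylation, which ring size secures (six- against eight-membered), and facial selectivity at C1, which the C7 centre secures. The 7-endo alcohol that a wrong-face closure would give is a diastereomer and should be removed by chromatography here, before C7 is erased.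

Step 6
Reactants: 14 (1S,5R,7S)-7-hydroxy-2-methoxy-5,8,8-trimethyl-1-(3-methylbut-2-en-1-yl)bicyclo[3.3.1]non-2-ene-4,9-dione
Product: 15 (1S,5R)-2-methoxy-5,8,8-trimethyl-1-(3-methylbut-2-en-1-yl)bicyclo[3.3.1]non-2-ene-4,7,9-trione
Conditions: Dess–Martin periodinane, CH2Cl2, 0 °C → 23 °C
Reagents that add atoms: none
Why: Dess–Martin oxidation of the secondary alcohol should give the C7 ketone and erases the C7 centre after it has fixed C1 and C5.

Step 7
Reactants: 15 (1S,5R)-2-methoxy-5,8,8-trimethyl-1-(3-methylbut-2-en-1-yl)bicyclo[3.3.1]non-2-ene-4,7,9-trione; 16 methyltriphenylphosphonium bromide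
Product: 17 (1S,5R)-2-methoxy-5,8,8-trimethyl-7-methylidene-1-(3-methylbut-2-en-1-yl)bicyclo[3.3.1]non-2-ene-4,9-dione
Conditions: 16, KOtBu, toluene, 23 °C; then 15, 80 °C
Reagents that add atoms: methyltriphenylphosphonium bromide (16), C[P+](c1ccccc1)(c1ccccc1)c1ccccc1.[Br-]
Why: Wittig methylenation should be selective for the C7 ketone, because C9 lies between two quaternary carbons and C4 is a deactivated vinylogous ester carbonyl.

Step 8
Reactants: 17 (1S,5R)-2-methoxy-5,8,8-trimethyl-7-methylidene-1-(3-methylbut-2-en-1-yl)bicyclo[3.3.1]non-2-ene-4,9-dione; 18 1-bromo-2-methylprop-1-ene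
Product: 20 (1S,5R,7R)-2-methoxy-5,8,8-trimethyl-1,7-bis(3-methylbut-2-en-1-yl)bicyclo[3.3.1]non-2-ene-4,9-dione, via B-alkyl-9-BBN 19 (not isolated)
Conditions: 9-BBN, THF, 23 °C; then 18, PdCl2(dppf) (5 mol %), K3PO4 (aq), DMF, 50 °C
Reagents that add atoms: 1-bromo-2-methylprop-1-ene (18), CC(C)=CBr
Why: Hydroboration with 9-BBN should touch only the 1,1-disubstituted alkene and deliver hydrogen to C7 from the open exo face (the endo face is blocked by the C2–C4 bridge), so the CH2–B arm is endo and C7 becomes (R); B-alkyl Suzuki–Miyaura coupling with the alkenyl bromide then completes the prenyl group.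

Step 9
Reactants: 20 (1S,5R,7R)-2-methoxy-5,8,8-trimethyl-1,7-bis(3-methylbut-2-en-1-yl)bicyclo[3.3.1]non-2-ene-4,9-dione; 21 isobutyryl chloride
Product: 22 (1S,5S,7R)-2-methoxy-5,8,8-trimethyl-1,7-bis(3-methylbut-2-en-1-yl)-3-(2-methylpropanoyl)bicyclo[3.3.1]non-2-ene-4,9-dione
Conditions: lithium 2,2,6,6-tetramethylpiperidide, THF, −78 °C; then 21, −78 °C → 0 °C
Reagents that add atoms: isobutyryl chloride (21), CC(C)C(Cl)=O
Why: Vinylic deprotonation at C3 of the β-methoxy enone by the hindered lithium amide and C-acylation of the vinyllithium should install the acyl group without touching any stereocentre (the change of the C5 descriptor is only a priority change).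

Step 10
Reactants: 22 (1S,5S,7R)-2-methoxy-5,8,8-trimethyl-1,7-bis(3-methylbut-2-en-1-yl)-3-(2-methylpropanoyl)bicyclo[3.3.1]non-2-ene-4,9-dione
Product: 23 (1R,5R,7R)-4-hydroxy-5,8,8-trimethyl-1,7-bis(3-methylbut-2-en-1-yl)-3-(2-methylpropanoyl)bicyclo[3.3.1]non-3-ene-2,9-dione (CNP0265287.1)
Conditions: LiCl, DMSO, 120 °C; 1 M HCl
Reagents that add atoms: none
Why: Chloride should attack the O-methyl group in an SN2 demethylation (Krapcho-type) and free the enolized β-triketone, which is the target after acidic work-up.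

Compound list
1 | isobutyric acid (2-methylpropanoic acid) | CC(C)C(=O)O | starting material
2 | methyl (E)-4-bromo-3-methoxybut-2-enoate | COC(=O)/C=C(\CBr)OC | starting material
3 | (E)-4,6-dimethoxy-2,2-dimethyl-6-oxohex-4-enoic acid | COC(=O)/C=C(\CC(C)(C)C(O)=O)OC | intermediate
4 | prenyl bromide (1-bromo-3-methylbut-2-ene) | CC(C)=CCBr | starting material
5 | (E)-4,6-dimethoxy-2,2-dimethyl-3-(3-methylbut-2-en-1-yl)-6-oxohex-4-enoic acid, racemic | COC(=O)/C=C(\C(CC=C(C)C)C(C)(C)C(O)=O)OC | intermediate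
6 | methyl 3-bromo-2-methylpropanoate, racemic | COC(=O)C(C)CBr | starting material
7 | methyl (E)-6-chloro-3-methoxy-5,5-dimethyl-4-(3-methylbut-2-en-1-yl)-6-oxohex-2-enoate (acid chloride of 5) | COC(=O)/C=C(\C(CC=C(C)C)C(C)(C)C(Cl)=O)OC | intermediate
8 | (3-methoxy-2-methyl-3-oxopropyl)zinc bromide | COC(=O)C(C)C[Zn]Br | intermediate
9 | dimethyl (E)-3-methoxy-5,5,8-trimethyl-4-(3-methylbut-2-en-1-yl)-6-oxonon-2-enedioate, mixture at C4 and C8 of the chain | COC(=O)/C=C(\C(CC=C(C)C)C(C)(C)C(=O)CC(C)C(=O)OC)OC | intermediate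
10 | dimethyl (2E,6S)-6-hydroxy-3-methoxy-5,5,8-trimethyl-4-(3-methylbut-2-en-1-yl)non-2-enedioate | COC(=O)/C=C(\C(CC=C(C)C)C(C)(C)[C@@H](O)CC(C)C(=O)OC)OC | intermediate
11 | methyl (2E)-3-methoxy-5-methyl-5-[(2S)-4-methyl-5-oxooxolan-2-yl]-4-(3-methylbut-2-en-1-yl)hex-2-enoate | COC(=O)/C=C(\C(CC=C(C)C)C(C)(C)[C@@H]1CC(C)C(=O)O1)OC | intermediate
12 | methyl (2E,6S)-6-hydroxy-3-methoxy-5,5,8-trimethyl-4-(3-methylbut-2-en-1-yl)-9-oxonona-2,8-dienoate (hydroxy ketene, present as its dilithium salt) | COC(=O)/C=C(\C(CC=C(C)C)C(C)(C)[C@@H](O)CC(C)=C=O)OC | intermediate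
13 | methyl (E)-3-[(1S,3S)-3-hydroxy-2,2,5-trimethyl-1-(3-methylbut-2-en-1-yl)-6-oxocyclohexyl]-3-methoxyprop-2-enoate | O[C@H]1CC(C)C(=O)[C@](CC=C(C)C)(/C(OC)=C\C(=O)OC)C1(C)C | intermediate
14 | (1S,5R,7S)-7-hydroxy-2-methoxy-5,8,8-trimethyl-1-(3-methylbut-2-en-1-yl)bicyclo[3.3.1]non-2-ene-4,9-dione | O[C@H]1C[C@@]2(C)C(=O)[C@](CC=C(C)C)(C(OC)=CC2=O)C1(C)C | intermediate
15 | (1S,5R)-2-methoxy-5,8,8-trimethyl-1-(3-methylbut-2-en-1-yl)bicyclo[3.3.1]non-2-ene-4,7,9-trione | O=C1C[C@@]2(C)C(=O)[C@](CC=C(C)C)(C(OC)=CC2=O)C1(C)C | intermediate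
16 | methyltriphenylphosphonium bromide | C[P+](c1ccccc1)(c1ccccc1)c1ccccc1.[Br-] | starting material
17 | (1S,5R)-2-methoxy-5,8,8-trimethyl-7-methylidene-1-(3-methylbut-2-en-1-yl)bicyclo[3.3.1]non-2-ene-4,9-dione | C=C1C[C@@]2(C)C(=O)[C@](CC=C(C)C)(C(OC)=CC2=O)C1(C)C | intermediate
18 | 1-bromo-2-methylprop-1-ene | CC(C)=CBr | starting material
19 | 9-{[(1S,5R,7R)-2-methoxy-5,8,8-trimethyl-1-(3-methylbut-2-en-1-yl)-4,9-dioxobicyclo[3.3.1]non-2-en-7-yl]methyl}-9-borabicyclo[3.3.1]nonane | C(B1C2CCCC1CCC2)[C@@H]3C[C@@]4(C)C(=O)[C@](CC=C(C)C)(C(OC)=CC4=O)C3(C)C | intermediate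
20 | (1S,5R,7R)-2-methoxy-5,8,8-trimethyl-1,7-bis(3-methylbut-2-en-1-yl)bicyclo[3.3.1]non-2-ene-4,9-dione | CC(C)=CC[C@@H]1C[C@@]2(C)C(=O)[C@](CC=C(C)C)(C(OC)=CC2=O)C1(C)C | intermediate
21 | isobutyryl chloride (2-methylpropanoyl chloride) | CC(C)C(Cl)=O | starting material
22 | (1S,5S,7R)-2-methoxy-5,8,8-trimethyl-1,7-bis(3-methylbut-2-en-1-yl)-3-(2-methylpropanoyl)bicyclo[3.3.1]non-2-ene-4,9-dione | CC(C)=CC[C@@H]1C[C@@]2(C)C(=O)[C@](CC=C(C)C)(C(OC)=C(C(=O)C(C)C)C2=O)C1(C)C | intermediate
23 | (1R,5R,7R)-4-hydroxy-5,8,8-trimethyl-1,7-bis(3-methylbut-2-en-1-yl)-3-(2-methylpropanoyl)bicyclo[3.3.1]non-3-ene-2,9-dione | CC(C)=CC[C@@H]1C[C@@]2(C)C(=O)[C@](CC=C(C)C)(C(=O)C(C(=O)C(C)C)=C2O)C1(C)C | target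

Total step count: 10. Longest linear sequence: 10 steps (from 1).

Steps most likely to fail

Step 5. Deprotonation at the hindered C1–H may be incomplete, release of the ketene from the lactone enolate may be slow, or the closures may revert (retro-Claisen by the freed C7 alkoxide or by methoxide). The fallback sets out from 11 and comes back at 14; it replaces the ketene by an acyl donor whose adduct cannot revert. The lactone is opened with MeNH(OMe)·HCl and AlMe3 to the hydroxy Weinreb amide F1, which is silylated with Et3SiCl and imidazole to the triethylsilyl ether F2. KN(SiMe3)2 (2.3 equiv, THF, −78 °C → 23 °C) should then acylate the C1 dienolate with the Weinreb amide (chelated tetrahedral adduct) to give the cyclohexanone F3 in the flask, and the same base should close the second ring by Dieckmann condensation to the bicyclic silyl ether F4. HF·pyridine returns 14. Should the facial preference at C1 be the opposite of the one expected, the antipodal catalyst in step 4 corrects it, since C7 is erased in step 6.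

Step 8. Hydroboration next to the quaternary C8 may be slow or may lose its facial selectivity, and the coupling of the neopentyl-type borane may stall. The fallback sets out from 15 and comes back at 20; it builds the endo side chain by radical reduction instead. Allylmagnesium bromide with CeCl3 should add to the C7 ketone from the exo face to give the tertiary alcohol F5, and methyl chlorooxoacetate with DMAP gives the methyl oxalate F6. Bu3SnH and AIBN (toluene, 110 °C) cleave the C7–O bond, and the C7 radical should take hydrogen from the exo face to give the endo-allyl compound F7. Cross-metathesis with 2-methylbut-2-ene (second-generation Grubbs catalyst) gives 20.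

Step 2. The dienolate may be alkylated at C3 (α) instead of C1 (γ), or the carboxylate may be O-alkylated. The fallback sets out from 3 and comes back at 5; it uses a β-keto ester polyanion, whose γ-alkylation is established. Aqueous HCl in THF hydrolyses the enol ether to the β-keto ester acid F8. Its trianion (LiN(i-Pr)2, 3.2 equiv) should be alkylated by prenyl bromide at the γ-carbon to give the keto acid F9. HC(OMe)3 and p-TsOH in methanol restore the (E)-methyl enol ether and give 5.

Further compounds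
F1 | step 5 | methyl (2E,6S)-6-hydroxy-3-methoxy-9-[methoxy(methyl)amino]-5,5,8-trimethyl-4-(3-methylbut-2-en-1-yl)-9-oxonon-2-enoate | COC(=O)/C=C(\C(CC=C(C)C)C(C)(C)[C@@H](O)CC(C)C(=O)N(C)OC)OC
F2 | step 5 | methyl (2E,6S)-3-methoxy-9-[methoxy(methyl)amino]-5,5,8-trimethyl-4-(3-methylbut-2-en-1-yl)-9-oxo-6-[(triethylsilyl)oxy]non-2-enoate | COC(=O)/C=C(\C(CC=C(C)C)C(C)(C)[C@@H](O[Si](CC)(CC)CC)CC(C)C(=O)N(C)OC)OC
F3 | step 5 | methyl (E)-3-methoxy-3-[(1S,3S)-2,2,5-trimethyl-1-(3-methylbut-2-en-1-yl)-6-oxo-3-[(triethylsilyl)oxy]cyclohexyl]prop-2-enoate | CC[Si](CC)(CC)O[C@H]1CC(C)C(=O)[C@](CC=C(C)C)(/C(OC)=C\C(=O)OC)C1(C)C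
F4 | step 5 | (1S,5R,7S)-2-methoxy-5,8,8-trimethyl-1-(3-methylbut-2-en-1-yl)-7-[(triethylsilyl)oxy]bicyclo[3.3.1]non-2-ene-4,9-dione | CC[Si](CC)(CC)O[C@H]1C[C@@]2(C)C(=O)[C@](CC=C(C)C)(C(OC)=CC2=O)C1(C)C
F5 | step 8 | (1S,5R,7R)-7-hydroxy-2-methoxy-5,8,8-trimethyl-1-(3-methylbut-2-en-1-yl)-7-(prop-2-en-1-yl)bicyclo[3.3.1]non-2-ene-4,9-dione | C=CC[C@@]1(O)C[C@@]2(C)C(=O)[C@](CC=C(C)C)(C(OC)=CC2=O)C1(C)C
F6 | step 8 | (1S,5R,7R)-2-methoxy-5,8,8-trimethyl-1-(3-methylbut-2-en-1-yl)-4,9-dioxo-7-(prop-2-en-1-yl)bicyclo[3.3.1]non-2-en-7-yl methyl oxalate | C=CC[C@@]1(OC(=O)C(=O)OC)C[C@@]2(C)C(=O)[C@](CC=C(C)C)(C(OC)=CC2=O)C1(C)C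
F7 | step 8 | (1S,5R,7R)-2-methoxy-5,8,8-trimethyl-1-(3-methylbut-2-en-1-yl)-7-(prop-2-en-1-yl)bicyclo[3.3.1]non-2-ene-4,9-dione | C=CC[C@@H]1C[C@@]2(C)C(=O)[C@](CC=C(C)C)(C(OC)=CC2=O)C1(C)C
F8 | step 2 | 6-methoxy-2,2-dimethyl-4,6-dioxohexanoic acid | COC(=O)CC(=O)CC(C)(C)C(O)=O
F9 | step 2 | 6-methoxy-2,2-dimethyl-3-(3-methylbut-2-en-1-yl)-4,6-dioxohexanoic acid | COC(=O)CC(=O)C(CC=C(C)C)C(C)(C)C(O)=O
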